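4 questions are asked of the west flask, and I mean to answer them through one ratio.

- west: starting material 0.050 M; partner 1.3 equiv; second substrate 5 equiv; the very flask that is asked about, followed so far
- flask: starting material 0.050 M; partner 1.30 equiv; second substrate 5.00 equiv; time 40 min

west run (percent of the starting material charged)

| time / min | target / % | starting material / % |
|---|---|---|
| 0.500 | 7.6 | 91.2 |
| 0.833 | 12.7 | 87.6 |
| 1.67 | 14.1 | 82.0 |
| 2.50 | 13.7 | 79.7 |
| 5.00 | 10.7 | 77.5 |
| 8.00 | 5.0 | 76.8 |

(scatter of a reading: 0.5 percentage points)

* the moment within 40 min at which there is most target
* the amount of target, in percent of the starting material charged, at that time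
* earliest time at which at least nineteen twentieths of that best amount are there, in min
* latest time at which they still are, in min

- the numbers in the tables scatter with a standard deviation of 0.5 percentage points

In the west run the starting material has lost 22.5% of its charge by 5.00 min and 23.2% by 8.00 min, although 1.3 equiv of partner went in, so the feed of target dies away. The reading at 1.67 min gives that feed a fading rate of 0.896 min⁻¹, while target falls between the last two readings at 0.254 min⁻¹, which I treat as a pseudo-first-order loss, slower than the feed fades.

Two extreme flasks can be solved in the head. If the whole feed came at once, target would start at that loss of starting material and sink exponentially; if target were never lost, it would climb towards that same loss. Up to its top the real curve lies under both; at the top feed equals loss, which places the top on the sinking curve, and after the top the real curve runs above that sinking curve.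

Leaving out target's own sinking puts the top at 1.41 min; putting that back gives 1.81 min, and going round until it stands still gives 1.97 min. So I carry the peak ratio, the best amount of target over all the starting material lost, 0.607, and my best is 14.1%. At 1.38 min and 2.81 min my curve keeps 0.952 and 0.941 of its top, so I take these as the edges.

The forecast says 1.9 min, 14.3%, and from 1.2 min to 2.8 min, holding that “Whatever drives it dies within a few minutes”.

The west flask gives 1.96 min, 14.4%, and from 1.34 min to 2.79 min.

    starting material + partner → target (k = 3.60 L mol⁻¹ min⁻¹)
    second substrate + partner → second product (k = 1.20 L mol⁻¹ min⁻¹)
    target ⇌ isomer of the product (K = 13.0, k = 0.210 min⁻¹)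
    starting material + target → side product (k = 0.250 L mol⁻¹ min⁻¹)
    partner → decomposed reagent (k = 0.480 min⁻¹)

In the west flask partner, the limiting reagent, feeds target while it falls to 16.4% of its charge at 1.96 min and 2.61% at 4.00 min, and target turns on into its isomer, which holds 19.5% at 20.0 min, when target is down to 1.70%. Its best over the 23.7% of starting material lost by 40.0 min is 0.606, beside the peak ratio of 0.607. The neighbour flask with 5.20 equiv of partner loses 69.0% of its starting material by 40.0 min, which times the peak ratio makes 41.9%, and its best stands at 44.0%.

All runs were generated by integration for an exercise; noise was put on by code.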